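**Retrosynthetic overview**
1. Target ⇐ bis-silyl ether of the angelate; the C8 ester, the exocyclic methylene (Mannich/elimination) and the two primary silyl ethers are handled last.
2. Ten-membered ring (second and last ring formed) ⇐ ring-closing metathesis giving the ring-cis C1=C10 trisubstituted olefin; the γ-lactone is the first ring formed.
3. C8 carbinol ⇐ Felkin–Anh hydride reduction of a C8 ketone, made by Barbier allylation of a lactone aldehyde with a 2-(silyloxymethyl)allyl bromide, then oxidation.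
4. Key fragment union ⇐ intermolecular Evans syn-aldol of a succinate-derived N-acyl oxazolidinone (C7, C8, C11, C12) with the aldehyde C1–C6/C15; it forms C6–C7, sets C6 and C7, and lactonises to the trans γ-lactone.
5. Aldehyde fragment ⇐ Evans alkylation of an N-hex-5-enoyl oxazolidinone with tert-butyl bromoacetate (sets C4).

Assumption: locants are germacrane-type labels for the target carbons (C6 = lactone O–CH; C7 = ring-fusion CH carrying C11; C8 = CH–O-angeloyl; C9 = CH2; C10 = olefinic C carrying C14H2OH; C1 = olefinic CH; C2, C3 = CH2; C4 = CH carrying C15H2OH; C5 = CH2; C11/C12/C13 = lactone α-C, C=O, exocyclic CH2). TBDPS = tert-butyldiphenylsilyl; TES = triethylsilyl.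

**Step 1**
Reactants: 1 (S)-4-benzyl-1,3-oxazolidin-2-one; 2 hex-5-enoic acid
Product: 4 (4S)-4-benzyl-3-(hex-5-enoyl)-1,3-oxazolidin-2-one, via hex-5-enoic pivalic anhydride 3 (not isolated)
Conditions: 2, PivCl, Et3N, THF, −20 °C; then 1, LiCl, rt
Reagents that add atoms: none
Why: Mixed-anhydride N-acylation of the oxazolidinone (LiCl-assisted); no stereocentre is formed.

**Step 2**
Reactants: 4 (4S)-4-benzyl-3-(hex-5-enoyl)-1,3-oxazolidin-2-one; 5 tert-butyl bromoacetate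
Product: 7 tert-butyl (3R)-3-[(4S)-4-benzyl-2-oxo-1,3-oxazolidine-3-carbonyl]hept-6-enoate, via sodium (Z)-enolate 6 (not isolated)
Conditions: NaN(SiMe3)2, THF, −78 °C; then 5, −78 → −40 °C
Reagents that add atoms: none
Why: Evans asymmetric enolate alkylation; the chelated (Z)-enolate is attacked on the face opposite the benzyl group, which sets C4 as (R).

**Step 3**
Reactants: 7 tert-butyl (3R)-3-[(4S)-4-benzyl-2-oxo-1,3-oxazolidine-3-carbonyl]hept-6-enoate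
Product: 8 tert-butyl (3R)-3-(hydroxymethyl)hept-6-enoate
Conditions: LiBH4, H2O (1 equiv), Et2O, 0 °C
Reagents that add atoms: none
Why: Reductive cleavage of the imide is faster than reduction of the hindered tert-butyl ester; the auxiliary is released and C4 is untouched.

**Step 4**
Reactants: 8 tert-butyl (3R)-3-(hydroxymethyl)hept-6-enoate
Product: 9 tert-butyl (3R)-3-[(TBDPS-oxy)methyl]hept-6-enoate
Conditions: TBDPSCl, imidazole, DMF, rt
Reagents that add atoms: tert-butyl(chloro)diphenylsilane, CC(C)(C)[Si](Cl)(c1ccccc1)c1ccccc1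
Why: Silylation of the primary alcohol; the robust TBDPS ether should survive every step until the final deprotection.

**Step 5**
Reactants: 9 tert-butyl (3R)-3-[(TBDPS-oxy)methyl]hept-6-enoate
Product: 11 (3R)-3-[(TBDPS-oxy)methyl]hept-6-enal, via aluminium hemiacetal 10 (not isolated)
Conditions: i-Bu2AlH (1.1 equiv), CH2Cl2, −78 °C; aq. potassium sodium tartrate
Reagents that add atoms: none
Why: Partial ester reduction stops at the tetrahedral aluminium hemiacetal at −78 °C, which gives the aldehyde on work-up.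

**Step 6**
Reactants: 1 (S)-4-benzyl-1,3-oxazolidin-2-one; 12 methyl 4-chloro-4-oxobutanoate
Product: 14 methyl 4-[(4S)-4-benzyl-2-oxo-1,3-oxazolidin-3-yl]-4-oxobutanoate, via N-lithio oxazolidinone 13 (not isolated)
Conditions: n-BuLi, THF, −78 °C; then 12, −78 → 0 °C
Reagents that add atoms: none
Why: N-acylation of the lithiated oxazolidinone by the acid chloride.

**Step 7**
Reactants: 14 methyl 4-[(4S)-4-benzyl-2-oxo-1,3-oxazolidin-3-yl]-4-oxobutanoate; 11 (3R)-3-[(TBDPS-oxy)methyl]hept-6-enal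
Product: 16 methyl (3S,4R,6R)-3-[(4S)-4-benzyl-2-oxo-1,3-oxazolidine-3-carbonyl]-4-hydroxy-6-[(TBDPS-oxy)methyl]dec-9-enoate, via (Z)-dibutylboron enolate 15 (not isolated)
Conditions: n-Bu2BOTf, i-Pr2NEt, CH2Cl2, −78 → 0 °C; then 11, −78 → 0 °C; pH 7 buffer, MeOH, 30% H2O2, 0 °C
Reagents that add atoms: none
Why: Evans syn-aldol reaction (key fragment union); the (Z)-boron enolate, formed only at the imide α-carbon, reacts through a Zimmerman–Traxler chair on the face away from the benzyl group, forming C6–C7 with C6 (R) and C7 (S), 6,7-syn.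

**Step 8**
Reactants: 16 methyl (3S,4R,6R)-3-[(4S)-4-benzyl-2-oxo-1,3-oxazolidine-3-carbonyl]-4-hydroxy-6-[(TBDPS-oxy)methyl]dec-9-enoate
Product: 17 (4S)-4-benzyl-3-[(2R,3S)-2-[(2R)-2-[(TBDPS-oxy)methyl]hex-5-en-1-yl]-5-oxooxolane-3-carbonyl]-1,3-oxazolidin-2-one
Conditions: p-TsOH·H2O (cat.), toluene, 50 °C
Reagents that add atoms: none
Why: Acid-catalysed lactonisation of the γ-hydroxy ester; the syn-aldol relationship becomes the trans-4,5-disubstituted γ-lactone without touching a stereocentre.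

**Step 9**
Reactants: 17 (4S)-4-benzyl-3-[(2R,3S)-2-[(2R)-2-[(TBDPS-oxy)methyl]hex-5-en-1-yl]-5-oxooxolane-3-carbonyl]-1,3-oxazolidin-2-one
Product: 19 (2R,3S)-2-[(2R)-2-[(TBDPS-oxy)methyl]hex-5-en-1-yl]-5-oxooxolane-3-carboxylic acid, via peroxy acid 18 (not isolated)
Conditions: LiOH, 30% H2O2, THF/H2O, 0 °C; Na2SO3; then 1 M HCl to pH 2
Reagents that add atoms: hydrogen peroxide, OO
Why: Hydroperoxide cleavage of the exocyclic imide carbonyl, then sulfite reduction of the peroxy acid; any lactone opened by hydroxide re-closes on acidification.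

**Step 10**
Reactants: 19 (2R,3S)-2-[(2R)-2-[(TBDPS-oxy)methyl]hex-5-en-1-yl]-5-oxooxolane-3-carboxylic acid
Product: 21 (4R,5R)-4-(hydroxymethyl)-5-[(2R)-2-[(TBDPS-oxy)methyl]hex-5-en-1-yl]oxolan-2-one, via isobutyl carbonic anhydride 20 (not isolated)
Conditions: i-BuOCOCl, N-methylmorpholine, THF, −15 °C; then NaBH4, H2O, −15 → 0 °C
Reagents that add atoms: none
Why: Mixed carbonic anhydride activation and borohydride reduction convert the acid into the primary alcohol without touching the lactone or the alkene.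

**Step 11**
Reactants: 21 (4R,5R)-4-(hydroxymethyl)-5-[(2R)-2-[(TBDPS-oxy)methyl]hex-5-en-1-yl]oxolan-2-one
Product: 22 (2R,3S)-2-[(2R)-2-[(TBDPS-oxy)methyl]hex-5-en-1-yl]-5-oxooxolane-3-carbaldehyde
Conditions: Dess–Martin periodinane, CH2Cl2, 0 °C → rt
Reagents that add atoms: none
Why: Dess–Martin oxidation under non-basic conditions; the trans C6/C7 arrangement is the thermodynamically preferred one, so C7 is not at risk.

**Step 12**
Reactants: 23 2-methylidenepropane-1,3-diol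
Product: 24 2-[(TBDPS-oxy)methyl]prop-2-en-1-ol
Conditions: TBDPSCl (1 equiv), imidazole, 23 (3 equiv), THF, 0 °C → rt
Reagents that add atoms: tert-butyl(chloro)diphenylsilane, CC(C)(C)[Si](Cl)(c1ccccc1)c1ccccc1
Why: Statistical monosilylation of the symmetrical diol used in excess.

**Step 13**
Reactants: 24 2-[(TBDPS-oxy)methyl]prop-2-en-1-ol
Product: 26 {[2-(bromomethyl)prop-2-en-1-yl]oxy}(tert-butyl)diphenylsilane, via allylic mesylate 25 (not isolated)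
Conditions: MsCl, Et3N, THF, 0 °C; then LiBr, rt
Reagents that add atoms: lithium bromide, [Li+].[Br-]
Why: Mesylation and SN2 displacement by bromide give the allylic bromide under non-acidic conditions.

**Step 14**
Reactants: 22 (2R,3S)-2-[(2R)-2-[(TBDPS-oxy)methyl]hex-5-en-1-yl]-5-oxooxolane-3-carbaldehyde; 26 {[2-(bromomethyl)prop-2-en-1-yl]oxy}(tert-butyl)diphenylsilane
Product: 28 (4R,5R)-4-[(1RS)-1-hydroxy-3-[(TBDPS-oxy)methyl]but-3-en-1-yl]-5-[(2R)-2-[(TBDPS-oxy)methyl]hex-5-en-1-yl]oxolan-2-one (C8 epimer mixture), via allylzinc bromide 27 (not isolated)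
Conditions: Zn dust, THF/sat. aq. NH4Cl, 0 °C → rt
Reagents that add atoms: none
Why: Barbier-type carbonyl allylation adds the C9–C10(=CH2)–C14 unit to the aldehyde chemoselectively; the C8 configuration is irrelevant because it is oxidised in step 15.

**Step 15**
Reactants: 28 (4R,5R)-4-[(1RS)-1-hydroxy-3-[(TBDPS-oxy)methyl]but-3-en-1-yl]-5-[(2R)-2-[(TBDPS-oxy)methyl]hex-5-en-1-yl]oxolan-2-one
Product: 29 (4S,5R)-4-[3-[(TBDPS-oxy)methyl]but-3-enoyl]-5-[(2R)-2-[(TBDPS-oxy)methyl]hex-5-en-1-yl]oxolan-2-one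
Conditions: Dess–Martin periodinane, NaHCO3, CH2Cl2, 0 °C
Reagents that add atoms: none
Why: Buffered Dess–Martin oxidation gives the β,γ-unsaturated ketone without moving the double bond into conjugation; the ketone is used directly.

**Step 16**
Reactants: 29 (4S,5R)-4-[3-[(TBDPS-oxy)methyl]but-3-enoyl]-5-[(2R)-2-[(TBDPS-oxy)methyl]hex-5-en-1-yl]oxolan-2-one
Product: 30 (4R,5R)-4-[(1R)-1-hydroxy-3-[(TBDPS-oxy)methyl]but-3-en-1-yl]-5-[(2R)-2-[(TBDPS-oxy)methyl]hex-5-en-1-yl]oxolan-2-one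
Conditions: LiBH(s-Bu)3 (L-Selectride), THF, −78 °C; AcOH quench at −78 °C
Reagents that add atoms: none
Why: Felkin–Anh ketone reduction; the bulky hydride attacks anti to the larger C6 branch on C7 and gives the (R)-carbinol at C8 (7,8-anti), and the cold acidic quench prevents translactonisation.

**Step 17**
Reactants: 30 (4R,5R)-4-[(1R)-1-hydroxy-3-[(TBDPS-oxy)methyl]but-3-en-1-yl]-5-[(2R)-2-[(TBDPS-oxy)methyl]hex-5-en-1-yl]oxolan-2-one
Product: 31 (4S,5R)-4-[(1R)-3-[(TBDPS-oxy)methyl]-1-(triethylsilyloxy)but-3-en-1-yl]-5-[(2R)-2-[(TBDPS-oxy)methyl]hex-5-en-1-yl]oxolan-2-one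
Conditions: Et3SiOTf, 2,6-lutidine, CH2Cl2, −78 → 0 °C
Reagents that add atoms: triethylsilyl trifluoromethanesulfonate, CC[Si](CC)(CC)OS(=O)(=O)C(F)(F)F
Why: Silylation of the C8 hydroxyl protects it against the strong base of step 19.

**Step 18**
Reactants: 31 (4S,5R)-4-[(1R)-3-[(TBDPS-oxy)methyl]-1-(triethylsilyloxy)but-3-en-1-yl]-5-[(2R)-2-[(TBDPS-oxy)methyl]hex-5-en-1-yl]oxolan-2-one
Product: 32 (3aS,4R,6E,10R,11aR)-6,10-bis[(TBDPS-oxy)methyl]-4-(triethylsilyloxy)-3a,4,5,8,9,10,11,11a-octahydrocyclodeca[b]furan-2(3H)-one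
Conditions: second-generation Grubbs catalyst RuCl2(=CHPh)(H2IMes)(PCy3) (15 mol %), toluene (1 mM), 80 °C
Reagents that add atoms: none
Why: Ring-closing metathesis of the mono- and 1,1-disubstituted olefins closes the ten-membered ring with loss of ethene; the trans-fused lactone holds the chains together and the less strained ring-cis olefin (6E by the sequence rules) forms under equilibrating conditions.

**Step 19**
Reactants: 32 (3aS,4R,6E,10R,11aR)-6,10-bis[(TBDPS-oxy)methyl]-4-(triethylsilyloxy)-3a,4,5,8,9,10,11,11a-octahydrocyclodeca[b]furan-2(3H)-one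
Product: 34 (3aS,4R,6E,10R,11aR)-3-[(dimethylamino)methyl]-6,10-bis[(TBDPS-oxy)methyl]-4-(triethylsilyloxy)-3a,4,5,8,9,10,11,11a-octahydrocyclodeca[b]furan-2(3H)-one (C11 epimers), via lithium enolate 33 (not isolated)
Conditions: LiN(i-Pr)2, THF, −78 °C; then Me2N=CH2+ I−, −78 → 0 °C
Reagents that add atoms: N,N-dimethylmethylideneammonium iodide (Eschenmoser's salt), C=[N+](C)C.[I-]
Why: Mannich aminomethylation of the lactone enolate at the only enolisable α-carbon; the new C11 centre is destroyed in step 20.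

**Step 20**
Reactants: 34 (3aS,4R,6E,10R,11aR)-3-[(dimethylamino)methyl]-6,10-bis[(TBDPS-oxy)methyl]-4-(triethylsilyloxy)-3a,4,5,8,9,10,11,11a-octahydrocyclodeca[b]furan-2(3H)-one
Product: 36 (3aS,4R,6E,10R,11aR)-6,10-bis[(TBDPS-oxy)methyl]-3-methylidene-4-(triethylsilyloxy)-3a,4,5,8,9,10,11,11a-octahydrocyclodeca[b]furan-2(3H)-one, via trimethylammonium iodide 35 (not isolated)
Conditions: MeI, CH2Cl2/MeOH, rt; then aq. NaHCO3, rt
Reagents that add atoms: none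
Why: N-methylation followed by E1cB (Hofmann-type) elimination of trimethylamine gives the α-methylene γ-lactone.

**Step 21**
Reactants: 36 (3aS,4R,6E,10R,11aR)-6,10-bis[(TBDPS-oxy)methyl]-3-methylidene-4-(triethylsilyloxy)-3a,4,5,8,9,10,11,11a-octahydrocyclodeca[b]furan-2(3H)-one
Product: 37 (3aR,4R,6E,10R,11aR)-4-hydroxy-6,10-bis[(TBDPS-oxy)methyl]-3-methylidene-3a,4,5,8,9,10,11,11a-octahydrocyclodeca[b]furan-2(3H)-one
Conditions: PPTS, MeOH/CH2Cl2, 0 °C → rt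
Reagents that add atoms: none
Why: Mild acid-catalysed methanolysis removes the secondary TES ether while the primary TBDPS ethers stay.

**Step 22**
Reactants: 37 (3aR,4R,6E,10R,11aR)-4-hydroxy-6,10-bis[(TBDPS-oxy)methyl]-3-methylidene-3a,4,5,8,9,10,11,11a-octahydrocyclodeca[b]furan-2(3H)-one; 38 angelic acid [(2Z)-2-methylbut-2-enoic acid]
Product: 40 (3aS,4R,6E,10R,11aR)-6,10-bis[(TBDPS-oxy)methyl]-3-methylidene-2-oxo-2,3,3a,4,5,8,9,10,11,11a-decahydrocyclodeca[b]furan-4-yl (2Z)-2-methylbut-2-enoate, via angelic 2,4,6-trichlorobenzoic anhydride 39 (not isolated)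
Conditions: 38, 2,4,6-trichlorobenzoyl chloride, Et3N, toluene, rt; then 37, 75 °C
Reagents that add atoms: none
Why: Yamaguchi-type mixed-anhydride esterification without DMAP acylates C8–OH and keeps the (Z)-geometry of the angelate.

**Step 23**
Reactants: 40 (3aS,4R,6E,10R,11aR)-6,10-bis[(TBDPS-oxy)methyl]-3-methylidene-2-oxo-2,3,3a,4,5,8,9,10,11,11a-decahydrocyclodeca[b]furan-4-yl (2Z)-2-methylbut-2-enoate
Product: 41 (3aS,4R,6E,10R,11aR)-6,10-bis(hydroxymethyl)-3-methylidene-2-oxo-2,3,3a,4,5,8,9,10,11,11a-decahydrocyclodeca[b]furan-4-yl (2Z)-2-methylbut-2-enoate (CNP0262807.1)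
Conditions: HF·pyridine, pyridine/THF, 0 °C → rt
Reagents that add atoms: none
Why: Buffered fluoride desilylation removes both primary TBDPS ethers without touching the angelate or the α-methylene lactone.

**Compound list**
1 | (S)-4-benzyl-1,3-oxazolidin-2-one | O=C1OC[C@H](Cc2ccccc2)N1 | starting material
2 | hex-5-enoic acid | C=CCCCC(=O)O | starting material
3 | hex-5-enoic pivalic anhydride | C=CCCCC(=O)OC(=O)C(C)(C)C | intermediate (not isolated)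
4 | (4S)-4-benzyl-3-(hex-5-enoyl)-1,3-oxazolidin-2-one | C=CCCCC(=O)N1[C@@H](Cc2ccccc2)COC1=O | intermediate
5 | tert-butyl bromoacetate | CC(C)(C)OC(=O)CBr | starting material
6 | sodium (Z)-enolate of imide 4 | C=CCC/C=C(\[O-])N1[C@@H](Cc2ccccc2)COC1=O.[Na+] | intermediate (not isolated)
7 | tert-butyl (3R)-3-[(4S)-4-benzyl-2-oxo-1,3-oxazolidine-3-carbonyl]hept-6-enoate | C=CCC[C@H](CC(=O)OC(C)(C)C)C(=O)N1[C@@H](Cc2ccccc2)COC1=O | intermediate
8 | tert-butyl (3R)-3-(hydroxymethyl)hept-6-enoate | C=CCC[C@H](CC(=O)OC(C)(C)C)CO | intermediate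
9 | tert-butyl (3R)-3-[(TBDPS-oxy)methyl]hept-6-enoate | C=CCC[C@H](CC(=O)OC(C)(C)C)CO[Si](c1ccccc1)(c1ccccc1)C(C)(C)C | intermediate
10 | diisobutylaluminium hemiacetal of ester 9 | C=CCC[C@H](CC(OC(C)(C)C)O[Al](CC(C)C)CC(C)C)CO[Si](c1ccccc1)(c1ccccc1)C(C)(C)C | intermediate (not isolated)
11 | (3R)-3-[(TBDPS-oxy)methyl]hept-6-enal | C=CCC[C@H](CC=O)CO[Si](c1ccccc1)(c1ccccc1)C(C)(C)C | intermediate
12 | methyl 4-chloro-4-oxobutanoate | COC(=O)CCC(=O)Cl | starting material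
13 | N-lithio derivative of oxazolidinone 1 | O=C1OC[C@H](Cc2ccccc2)N1[Li] | intermediate (not isolated)
14 | methyl 4-[(4S)-4-benzyl-2-oxo-1,3-oxazolidin-3-yl]-4-oxobutanoate | COC(=O)CCC(=O)N1[C@@H](Cc2ccccc2)COC1=O | intermediate
15 | (Z)-dibutylboron enolate of imide 14 | CCCCB(CCCC)O/C(=C\CC(=O)OC)N1[C@@H](Cc2ccccc2)COC1=O | intermediate (not isolated)
16 | methyl (3S,4R,6R)-3-[(4S)-4-benzyl-2-oxo-1,3-oxazolidine-3-carbonyl]-4-hydroxy-6-[(TBDPS-oxy)methyl]dec-9-enoate | COC(=O)C[C@H](C(=O)N1[C@@H](Cc2ccccc2)COC1=O)[C@H](O)C[C@H](CO[Si](c3ccccc3)(c3ccccc3)C(C)(C)C)CCC=C | intermediate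
17 | (4S)-4-benzyl-3-[(2R,3S)-2-[(2R)-2-[(TBDPS-oxy)methyl]hex-5-en-1-yl]-5-oxooxolane-3-carbonyl]-1,3-oxazolidin-2-one | O=C1C[C@H](C(=O)N2[C@@H](Cc3ccccc3)COC2=O)[C@@H](C[C@H](CO[Si](c3ccccc3)(c3ccccc3)C(C)(C)C)CCC=C)O1 | intermediate
18 | (2R,3S)-2-[(2R)-2-[(TBDPS-oxy)methyl]hex-5-en-1-yl]-5-oxooxolane-3-carboperoxoic acid | O=C1C[C@H](C(=O)OO)[C@@H](C[C@H](CO[Si](c2ccccc2)(c2ccccc2)C(C)(C)C)CCC=C)O1 | intermediate (not isolated)
19 | (2R,3S)-2-[(2R)-2-[(TBDPS-oxy)methyl]hex-5-en-1-yl]-5-oxooxolane-3-carboxylic acid | O=C1C[C@H](C(=O)O)[C@@H](C[C@H](CO[Si](c2ccccc2)(c2ccccc2)C(C)(C)C)CCC=C)O1 | intermediate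
20 | isobutyl carbonic anhydride of acid 19 | O=C1C[C@H](C(=O)OC(=O)OCC(C)C)[C@@H](C[C@H](CO[Si](c2ccccc2)(c2ccccc2)C(C)(C)C)CCC=C)O1 | intermediate (not isolated)
21 | (4R,5R)-4-(hydroxymethyl)-5-[(2R)-2-[(TBDPS-oxy)methyl]hex-5-en-1-yl]oxolan-2-one | O=C1C[C@H](CO)[C@@H](C[C@H](CO[Si](c2ccccc2)(c2ccccc2)C(C)(C)C)CCC=C)O1 | intermediate
22 | (2R,3S)-2-[(2R)-2-[(TBDPS-oxy)methyl]hex-5-en-1-yl]-5-oxooxolane-3-carbaldehyde | O=C1C[C@H](C=O)[C@@H](C[C@H](CO[Si](c2ccccc2)(c2ccccc2)C(C)(C)C)CCC=C)O1 | intermediate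
23 | 2-methylidenepropane-1,3-diol | C=C(CO)CO | starting material
24 | 2-[(TBDPS-oxy)methyl]prop-2-en-1-ol | C=C(CO)CO[Si](c1ccccc1)(c1ccccc1)C(C)(C)C | intermediate
25 | 2-[(TBDPS-oxy)methyl]prop-2-en-1-yl methanesulfonate | C=C(COS(C)(=O)=O)CO[Si](c1ccccc1)(c1ccccc1)C(C)(C)C | intermediate (not isolated)
26 | {[2-(bromomethyl)prop-2-en-1-yl]oxy}(tert-butyl)diphenylsilane | C=C(CBr)CO[Si](c1ccccc1)(c1ccccc1)C(C)(C)C | intermediate
27 | allylzinc bromide from bromide 26 | C=C(C[Zn]Br)CO[Si](c1ccccc1)(c1ccccc1)C(C)(C)C | intermediate (not isolated)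
28 | (4R,5R)-4-[(1RS)-1-hydroxy-3-[(TBDPS-oxy)methyl]but-3-en-1-yl]-5-[(2R)-2-[(TBDPS-oxy)methyl]hex-5-en-1-yl]oxolan-2-one | O=C1C[C@H](C(O)CC(=C)CO[Si](c2ccccc2)(c2ccccc2)C(C)(C)C)[C@@H](C[C@H](CO[Si](c2ccccc2)(c2ccccc2)C(C)(C)C)CCC=C)O1 | intermediate
29 | (4S,5R)-4-[3-[(TBDPS-oxy)methyl]but-3-enoyl]-5-[(2R)-2-[(TBDPS-oxy)methyl]hex-5-en-1-yl]oxolan-2-one | O=C1C[C@H](C(=O)CC(=C)CO[Si](c2ccccc2)(c2ccccc2)C(C)(C)C)[C@@H](C[C@H](CO[Si](c2ccccc2)(c2ccccc2)C(C)(C)C)CCC=C)O1 | intermediate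
30 | (4R,5R)-4-[(1R)-1-hydroxy-3-[(TBDPS-oxy)methyl]but-3-en-1-yl]-5-[(2R)-2-[(TBDPS-oxy)methyl]hex-5-en-1-yl]oxolan-2-one | O=C1C[C@H]([C@H](O)CC(=C)CO[Si](c2ccccc2)(c2ccccc2)C(C)(C)C)[C@@H](C[C@H](CO[Si](c2ccccc2)(c2ccccc2)C(C)(C)C)CCC=C)O1 | intermediate
31 | (4S,5R)-4-[(1R)-3-[(TBDPS-oxy)methyl]-1-(triethylsilyloxy)but-3-en-1-yl]-5-[(2R)-2-[(TBDPS-oxy)methyl]hex-5-en-1-yl]oxolan-2-one | O=C1C[C@H]([C@H](O[Si](CC)(CC)CC)CC(=C)CO[Si](c2ccccc2)(c2ccccc2)C(C)(C)C)[C@@H](C[C@H](CO[Si](c2ccccc2)(c2ccccc2)C(C)(C)C)CCC=C)O1 | intermediate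
32 | (3aS,4R,6E,10R,11aR)-6,10-bis[(TBDPS-oxy)methyl]-4-(triethylsilyloxy)-3a,4,5,8,9,10,11,11a-octahydrocyclodeca[b]furan-2(3H)-one | O=C1O[C@@H]2C[C@H](CO[Si](c3ccccc3)(c3ccccc3)C(C)(C)C)CC/C=C(/CO[Si](c3ccccc3)(c3ccccc3)C(C)(C)C)C[C@@H](O[Si](CC)(CC)CC)[C@H]2C1 | intermediate
33 | lithium enolate of lactone 32 | [Li+].[O-]C1O[C@@H]2C[C@H](CO[Si](c3ccccc3)(c3ccccc3)C(C)(C)C)CC/C=C(/CO[Si](c3ccccc3)(c3ccccc3)C(C)(C)C)C[C@@H](O[Si](CC)(CC)CC)[C@H]2C=1 | intermediate (not isolated)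
34 | (3aS,4R,6E,10R,11aR)-3-[(dimethylamino)methyl]-6,10-bis[(TBDPS-oxy)methyl]-4-(triethylsilyloxy)-3a,4,5,8,9,10,11,11a-octahydrocyclodeca[b]furan-2(3H)-one (C11 epimers) | CN(C)CC1C(=O)O[C@@H]2C[C@H](CO[Si](c3ccccc3)(c3ccccc3)C(C)(C)C)CC/C=C(/CO[Si](c3ccccc3)(c3ccccc3)C(C)(C)C)C[C@@H](O[Si](CC)(CC)CC)[C@@H]12 | intermediate
35 | trimethylammonium iodide of amine 34 | C[N+](C)(C)CC1C(=O)O[C@@H]2C[C@H](CO[Si](c3ccccc3)(c3ccccc3)C(C)(C)C)CC/C=C(/CO[Si](c3ccccc3)(c3ccccc3)C(C)(C)C)C[C@@H](O[Si](CC)(CC)CC)[C@@H]12.[I-] | intermediate (not isolated)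
36 | (3aS,4R,6E,10R,11aR)-6,10-bis[(TBDPS-oxy)methyl]-3-methylidene-4-(triethylsilyloxy)-3a,4,5,8,9,10,11,11a-octahydrocyclodeca[b]furan-2(3H)-one | C=C1C(=O)O[C@@H]2C[C@H](CO[Si](c3ccccc3)(c3ccccc3)C(C)(C)C)CC/C=C(/CO[Si](c3ccccc3)(c3ccccc3)C(C)(C)C)C[C@@H](O[Si](CC)(CC)CC)[C@@H]12 | intermediate
37 | (3aR,4R,6E,10R,11aR)-4-hydroxy-6,10-bis[(TBDPS-oxy)methyl]-3-methylidene-3a,4,5,8,9,10,11,11a-octahydrocyclodeca[b]furan-2(3H)-one | C=C1C(=O)O[C@@H]2C[C@H](CO[Si](c3ccccc3)(c3ccccc3)C(C)(C)C)CC/C=C(/CO[Si](c3ccccc3)(c3ccccc3)C(C)(C)C)C[C@@H](O)[C@@H]12 | intermediate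
38 | angelic acid, (2Z)-2-methylbut-2-enoic acid | C/C=C(/C)C(=O)O | starting material
39 | angelic 2,4,6-trichlorobenzoic anhydride | C/C=C(/C)C(=O)OC(=O)c1c(Cl)cc(Cl)cc1Cl | intermediate (not isolated)
40 | (3aS,4R,6E,10R,11aR)-6,10-bis[(TBDPS-oxy)methyl]-3-methylidene-2-oxo-2,3,3a,4,5,8,9,10,11,11a-decahydrocyclodeca[b]furan-4-yl (2Z)-2-methylbut-2-enoate | C=C1C(=O)O[C@@H]2C[C@H](CO[Si](c3ccccc3)(c3ccccc3)C(C)(C)C)CC/C=C(/CO[Si](c3ccccc3)(c3ccccc3)C(C)(C)C)C[C@@H](OC(=O)/C(C)=C\C)[C@@H]12 | intermediate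
41 | (3aS,4R,6E,10R,11aR)-6,10-bis(hydroxymethyl)-3-methylidene-2-oxo-2,3,3a,4,5,8,9,10,11,11a-decahydrocyclodeca[b]furan-4-yl (2Z)-2-methylbut-2-enoate | C=C1C(=O)O[C@@H]2C[C@H](CO)CC/C=C(/CO)C[C@@H](OC(=O)/C(C)=C\C)[C@@H]12 | target

**Step count and risks**
Total step count: 23. Longest linear sequence: 20 steps (steps 1–5, 7–11, 14–23).

Most likely to fail:

Step 18 (ring-closing metathesis). A strained ten-membered carbocycle with a trisubstituted olefin must form from a hindered 1,1-disubstituted alkene; oligomerisation or olefin migration may win. The fallback sets out from aldehyde 22 and comes back at macrocycle 32; it closes the ring by C–C bond formation to a carbonyl and makes the allylic alcohol by transposition. Barbier reaction of 22 with 2,3-dibromopropene (Zn, THF/aq. NH4Cl) gives the 2-bromoallyl carbinol mixture F1. Dess–Martin oxidation gives bromo ketone F2, LiBH(s-Bu)3 gives (1R)-bromo alcohol F3, and Et3SiOTf/2,6-lutidine gives silyl ether F4. OsO4 (cat.)/NaIO4/2,6-lutidine cleaves only the monosubstituted olefin (the bromoalkene is electron-poor) to aldehyde F5. An intramolecular Nozaki–Hiyama–Kishi reaction (CrCl2, NiCl2 cat., DMSO, high dilution) forms the C1–C10 bond and gives the ten-membered exo-methylene allylic alcohol F6. Ph3SiOReO3-catalysed 1,3-transposition moves the hydroxyl to C14 and the double bond into the ring, giving primary allylic alcohol F7; the ring-cis olefin is the less strained isomer under these equilibrating conditions. TBDPSCl/imidazole then gives 32.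

Step 16 (facial selectivity of the C8 ketone reduction). The selectivity rests on Felkin–Anh control by the ring carbon C7 alone, and ketone 29 can enolise towards conjugation. The fallback sets out from 28 and comes back at 30; it sets C8 by SN2 inversion instead of facial selectivity. The (1S)-epimer F8, the expected Felkin–Anh major component of Barbier mixture 28, is separated by chromatography. A Mitsunobu reaction with chloroacetic acid (PPh3, DIAD, toluene) inverts it to the (1R)-chloroacetate F9. Thiourea/NaHCO3 in EtOH removes the chloroacetyl group under near-neutral conditions and gives 30.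

Step 22 (angeloylation). The hindered secondary C8 hydroxyl is slow to acylate, and activated angelic acid can isomerise to the tiglate. The fallback sets out from 37 and comes back at 40; it builds the (Z)-olefin on the molecule instead of carrying it through an activation step. Esterification of 37 with 2-(diphenoxyphosphoryl)propanoic acid (DCC, DMAP cat., CH2Cl2) gives phosphonate ester F10. An Ando-type (Z)-selective Horner–Wadsworth–Emmons olefination with acetaldehyde (NaH, THF, −78 °C) then gives 40.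

**Further compounds**
F1 | step 18 | (4R,5R)-4-[(1RS)-3-bromo-1-hydroxybut-3-en-1-yl]-5-[(2R)-2-[(TBDPS-oxy)methyl]hex-5-en-1-yl]oxolan-2-one | O=C1C[C@H](C(O)CC(Br)=C)[C@@H](C[C@H](CO[Si](c2ccccc2)(c2ccccc2)C(C)(C)C)CCC=C)O1
F2 | step 18 | (4S,5R)-4-(3-bromobut-3-enoyl)-5-[(2R)-2-[(TBDPS-oxy)methyl]hex-5-en-1-yl]oxolan-2-one | O=C1C[C@H](C(=O)CC(Br)=C)[C@@H](C[C@H](CO[Si](c2ccccc2)(c2ccccc2)C(C)(C)C)CCC=C)O1
F3 | step 18 | (4R,5R)-4-[(1R)-3-bromo-1-hydroxybut-3-en-1-yl]-5-[(2R)-2-[(TBDPS-oxy)methyl]hex-5-en-1-yl]oxolan-2-one | O=C1C[C@H]([C@H](O)CC(Br)=C)[C@@H](C[C@H](CO[Si](c2ccccc2)(c2ccccc2)C(C)(C)C)CCC=C)O1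
F4 | step 18 | (4S,5R)-4-[(1R)-3-bromo-1-(triethylsilyloxy)but-3-en-1-yl]-5-[(2R)-2-[(TBDPS-oxy)methyl]hex-5-en-1-yl]oxolan-2-one | O=C1C[C@H]([C@H](O[Si](CC)(CC)CC)CC(Br)=C)[C@@H](C[C@H](CO[Si](c2ccccc2)(c2ccccc2)C(C)(C)C)CCC=C)O1
F5 | step 18 | (4R)-5-[(2R,3S)-3-[(1R)-3-bromo-1-(triethylsilyloxy)but-3-en-1-yl]-5-oxooxolan-2-yl]-4-[(TBDPS-oxy)methyl]pentanal | O=C1C[C@H]([C@H](O[Si](CC)(CC)CC)CC(Br)=C)[C@@H](C[C@H](CO[Si](c2ccccc2)(c2ccccc2)C(C)(C)C)CCC=O)O1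
F6 | step 18 | (3aS,4R,10R,11aR)-7-hydroxy-6-methylidene-10-[(TBDPS-oxy)methyl]-4-(triethylsilyloxy)decahydrocyclodeca[b]furan-2(3H)-one (C1 epimers) | O=C1O[C@@H]2C[C@H](CO[Si](c3ccccc3)(c3ccccc3)C(C)(C)C)CCC(O)C(=C)C[C@@H](O[Si](CC)(CC)CC)[C@H]2C1
F7 | step 18 | (3aS,4R,6E,10R,11aR)-6-(hydroxymethyl)-10-[(TBDPS-oxy)methyl]-4-(triethylsilyloxy)-3a,4,5,8,9,10,11,11a-octahydrocyclodeca[b]furan-2(3H)-one | O=C1O[C@@H]2C[C@H](CO[Si](c3ccccc3)(c3ccccc3)C(C)(C)C)CC/C=C(/CO)C[C@@H](O[Si](CC)(CC)CC)[C@H]2C1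
F8 | step 16 | (4R,5R)-4-[(1S)-1-hydroxy-3-[(TBDPS-oxy)methyl]but-3-en-1-yl]-5-[(2R)-2-[(TBDPS-oxy)methyl]hex-5-en-1-yl]oxolan-2-one | O=C1C[C@H]([C@@H](O)CC(=C)CO[Si](c2ccccc2)(c2ccccc2)C(C)(C)C)[C@@H](C[C@H](CO[Si](c2ccccc2)(c2ccccc2)C(C)(C)C)CCC=C)O1
F9 | step 16 | (1R)-1-[(2R,3S)-2-[(2R)-2-[(TBDPS-oxy)methyl]hex-5-en-1-yl]-5-oxooxolan-3-yl]-3-[(TBDPS-oxy)methyl]but-3-en-1-yl chloroacetate | O=C1C[C@H]([C@H](OC(=O)CCl)CC(=C)CO[Si](c2ccccc2)(c2ccccc2)C(C)(C)C)[C@@H](C[C@H](CO[Si](c2ccccc2)(c2ccccc2)C(C)(C)C)CCC=C)O1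
F10 | step 22 | (3aS,4R,6E,10R,11aR)-6,10-bis[(TBDPS-oxy)methyl]-3-methylidene-2-oxo-2,3,3a,4,5,8,9,10,11,11a-decahydrocyclodeca[b]furan-4-yl 2-(diphenoxyphosphoryl)propanoate | C=C1C(=O)O[C@@H]2C[C@H](CO[Si](c3ccccc3)(c3ccccc3)C(C)(C)C)CC/C=C(/CO[Si](c3ccccc3)(c3ccccc3)C(C)(C)C)C[C@@H](OC(=O)C(C)P(=O)(Oc3ccccc3)Oc3ccccc3)[C@@H]12
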